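**Plan** (target numbered as 4,8-dibromo-9-chloro-5,5,9-trimethyl-1-methylidenespiro[5.5]undecan-2-ol; ring A = C1–C6, ring B = C6–C11)
1. Retrosynthetic cuts, in order: C2–OH and C1=CH2 (back to a C1 ketone); C9–C10 of ring B together with C8–Br; C5–C6 of ring A together with C4–Br; then C2–C3 and C6–C7, leaving prenol, 5-methylisoxazole and (E)-1,3-dichlorobut-2-ene.
2. Forward: an acyclic bromochloride/β-ketonitrile chain is assembled, ring A closes first at C5–C6, ring B then closes at C9–C10, and the C1/C2 allylic alcohol is finished last.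
3. Enabling feature: C9 of ring B is fully substituted, carries Cl and CH3, and sits next to the brominated C8. It is therefore the carbon of a chlorine-stabilised, bromine-bridged cation, and opening that ion with carbon C10 makes the ring and both carbon–halogen stereocentres in one event.
4. Stereochemistry: C4 from a catalytic enantioselective bromochlorination; C6 from the chair closure of ring A (nitrile axial); C8 and C9 from the chair closure of ring B and the E geometry of the chloroalkene; C2 from a reagent-controlled ketone reduction.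

Key step: step 9

Assumption: (E)-1,3-dichlorobut-2-ene (Cl trans to CH2Cl) is used as the pure geometric isomer; atom labels C1–C11 in the Why lines are those of the target, also for intermediates.

**Route**

Step 1
Reactants: 1 3-methylbut-2-en-1-ol
Product: 2 (2R)-2-bromo-3-chloro-3-methylbutan-1-ol
Conditions: NBS, ClTi(OiPr)3, chiral tridentate salicylaldimine–amino alcohol ligand (20 mol %, enantiomer that gives 2R), hexanes, −20 °C
Reagents that add atoms: N-bromosuccinimide, O=C1CCC(=O)N1Br; chlorotitanium triisopropoxide, CC(C)O[Ti](Cl)(OC(C)C)OC(C)C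
Why: The titanium-bound allylic alcohol takes Br+ at C4 and titanium-delivered chloride at the tertiary C5 in an anti addition inside the chiral Schiff-base complex (catalytic enantioselective bromochlorination of allylic alcohols), so the ligand should set C4 as R.

Step 2
Reactants: 2 (2R)-2-bromo-3-chloro-3-methylbutan-1-ol
Product: 3 (2R)-2-bromo-3-chloro-3-methylbutyl trifluoromethanesulfonate
Conditions: Tf2O, 2,6-lutidine, CH2Cl2, −78 °C
Reagents that add atoms: trifluoromethanesulfonic anhydride, O=S(=O)(OS(=O)(=O)C(F)(F)F)C(F)(F)F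
Why: O-sulfonylation of the primary alcohol at low temperature makes C3 a leaving group without touching the stereocentre.

Step 3
Reactants: 4 5-methylisoxazole; 5 (E)-1,3-dichlorobut-2-ene
Product: 7 (4E)-2-acetyl-5-chlorohex-4-enenitrile, via sodium cyanoacetone enolate 6 (not isolated)
Conditions: NaOEt, EtOH, 0 °C; then 5, NaI (cat.), 23 °C
Reagents that add atoms: none
Why: Ethoxide removes H3 of the isoxazole and the N–O bond opens to the cyanoacetone enolate (base-induced isoxazole ring opening), which is C-alkylated by the allylic chloride in an SN2 reaction that leaves the vinylic chloride and its E geometry untouched; the new stereocentre is racemic and enolisable, which is of no consequence.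

Step 4
Reactants: 7 (4E)-2-acetyl-5-chlorohex-4-enenitrile; 3 (2R)-2-bromo-3-chloro-3-methylbutyl trifluoromethanesulfonate
Product: 8 (6R)-6-bromo-7-chloro-2-[(2E)-3-chlorobut-2-en-1-yl]-7-methyl-3-oxooctanenitrile (both C2 epimers)
Conditions: LDA (2.2 equiv), THF, −78 → 0 °C; then 3, −78 °C; aqueous NH4Cl
Reagents that add atoms: none
Why: The dianion of the β-ketonitrile reacts at its more basic γ-carbon (as in acetoacetate dianion alkylation) and should displace the primary triflate at −78 °C faster than it eliminates, forming C2–C3 without touching C4.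

Step 5
Reactants: 8 (6R)-6-bromo-7-chloro-2-[(2E)-3-chlorobut-2-en-1-yl]-7-methyl-3-oxooctanenitrile
Product: 9 (1R,3R)-3-bromo-1-[(2E)-3-chlorobut-2-en-1-yl]-2,2-dimethyl-6-oxocyclohexane-1-carbonitrile
Conditions: (CF3)2CHOH, 2,6-di-tert-butyl-4-methylpyridine, 23 °C
Reagents that add atoms: none
Why: In the ionising, non-nucleophilic solvent the tertiary chloride leaves with participation of the neighbouring bromine, and the enantiopure bromonium ion is opened at C5 by the enol carbon C6 through a chair (solvolytic bromonium-ion cyclisation with a 1,3-dicarbonyl-type carbon nucleophile, as known for β-keto esters); bromine must be equatorial and the linear nitrile, the smallest substituent, should take the axial site, which sets C6 with the chlorobutenyl arm cis to bromine.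

Step 6
Reactants: 9 (1R,3R)-3-bromo-1-[(2E)-3-chlorobut-2-en-1-yl]-2,2-dimethyl-6-oxocyclohexane-1-carbonitrile
Product: 10 (1S,3R)-3-bromo-1-[(2E)-3-chlorobut-2-en-1-yl]-6-hydroxy-2,2-dimethylcyclohexane-1-carbaldehyde (both C6 epimers)
Conditions: i-Bu2AlH (4 equiv), CH2Cl2, −78 → 0 °C; aqueous potassium sodium tartrate
Reagents that add atoms: water, O
Why: i-Bu2AlH stops at the N-aluminio imine of the nitrile, which is hydrolysed to the aldehyde on work-up (nitrile-to-aldehyde reduction), and reduces the ketone to an alcohol whose configuration is irrelevant because it is reoxidised in step 7.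

Step 7
Reactants: 10 (1S,3R)-3-bromo-1-[(2E)-3-chlorobut-2-en-1-yl]-6-hydroxy-2,2-dimethylcyclohexane-1-carbaldehyde
Product: 11 (1R,3R)-3-bromo-1-[(2E)-3-chlorobut-2-en-1-yl]-2,2-dimethyl-6-oxocyclohexane-1-carbaldehyde
Conditions: Dess–Martin periodinane, NaHCO3, CH2Cl2, 0 → 23 °C
Reagents that add atoms: none
Why: Dess–Martin oxidation under buffered, non-basic conditions returns the C1 ketone and should not cleave the non-enolisable β-keto aldehyde by a retro-Claisen path.

Step 8
Reactants: 11 (1R,3R)-3-bromo-1-[(2E)-3-chlorobut-2-en-1-yl]-2,2-dimethyl-6-oxocyclohexane-1-carbaldehyde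
Product: 12 (2S,4R)-4-bromo-2-[(2E)-3-chlorobut-2-en-1-yl]-3,3-dimethyl-2-[(E)-2-(trimethylsilyl)ethenyl]cyclohexan-1-one
Conditions: CrCl2 (8 equiv), Me3SiCHBr2 (2 equiv), THF, 25 °C
Reagents that add atoms: (dibromomethyl)trimethylsilane, C[Si](C)(C)C(Br)Br
Why: The geminal dichromium reagent adds to aldehydes much faster than to ketones and eliminates to the E-vinylsilane (Takai–Utimoto olefination), under conditions too weakly basic to cleave the β-keto aldehyde or disturb the alkyl bromide.

Step 9
Reactants: 12 (2S,4R)-4-bromo-2-[(2E)-3-chlorobut-2-en-1-yl]-3,3-dimethyl-2-[(E)-2-(trimethylsilyl)ethenyl]cyclohexan-1-one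
Product: 13 (4R,6S,9S,10S)-4,10-dibromo-9-chloro-5,5,9-trimethylspiro[5.5]undec-7-en-1-one
Conditions: [Et2SBr][SbCl5Br] (1.1 equiv), 2,6-di-tert-butyl-4-methylpyridine, MeNO2, −25 °C
Reagents that add atoms: bromodiethylsulfonium bromopentachloroantimonate, CC[S+](Br)CC.Cl[Sb-](Cl)(Cl)(Cl)(Cl)Br
Why: Proposed new method: Br+ adds to the (E)-chloroalkene at C8, the charge settles on C9 as a tertiary cation stabilised by the chlorine lone pair and bridged by bromine, and the vinylsilane attacks it through its silicon-bearing carbon C10 (ipso attack), after which the β-silyl cation at C11 loses Me3Si+ to leave the C10=C11 alkene; the closest known reactions are bromonium-ion-induced cation–olefin cyclisations with non-nucleophilic Br+ donors, vinylsilane-terminated cationic cyclisations in the endocyclic mode, and chloro-olefin annulations that pass through a chlorine-stabilised cation, but a chloroalkene has not been used as the bromonium-ion initiator. Ring B closes in the 6-endo mode with respect to the activated C8=C9 bond, through a chair in which C5 (the CMe2 carbon of ring A) is equatorial and C1 is axial. C8 is set because carbon must open the bromonium ion anti, which puts bromine equatorial and cis to C5; C9 is set by the E geometry of the alkene, which places chlorine equatorial (trans to bromine) and methyl axial; both are tied to C6 by the strong preference of the quaternary C5 for the equatorial site. The step needs chemoselectivity for the chloroalkene over the vinylsilane and carbon capture in preference to halide capture: the two π bonds are of similar nucleophilicity, bromonium transfer between alkenes is reversible, only the ion on the chloroalkene has a nucleophile placed for six-ring closure, the vinylsilane sits on a neopentyl carbon next to the carbonyl, and SbCl5Br− is a poor halide donor at low temperature.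

Step 10
Reactants: 13 (4R,6S,9S,10S)-4,10-dibromo-9-chloro-5,5,9-trimethylspiro[5.5]undec-7-en-1-one
Product: 14 (4R,6R,8S,9S)-4,8-dibromo-9-chloro-5,5,9-trimethylspiro[5.5]undecan-1-one
Conditions: 2-nitrobenzenesulfonyl hydrazide (excess), Et3N, CH2Cl2, 23 °C
Reagents that add atoms: none
Why: Diimide transfers H2 to the cis-disubstituted C10=C11 alkene in a concerted, metal-free step that cannot hydrogenolyse C–Br or the allylic C–Cl bond and does not touch the ketone (diimide reduction).

Step 11
Reactants: 14 (4R,6R,8S,9S)-4,8-dibromo-9-chloro-5,5,9-trimethylspiro[5.5]undecan-1-one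
Product: 15 (2R,6S,8S,9S)-2,8-dibromo-9-chloro-1,1,9-trimethyl-5-methylidenespiro[5.5]undecane
Conditions: Cp2TiMe2, toluene, 65 °C, dark
Reagents that add atoms: dimethyltitanocene, [Ti+4].[CH3-].[CH3-].c1cc[cH-]c1.c1cc[cH-]c1
Why: Dimethyltitanocene gives Cp2Ti=CH2 on heating, which methylenates hindered, enolisable ketones under non-basic conditions (Petasis olefination), so the tertiary chloride and both bromides should not eliminate.

Step 12
Reactants: 15 (2R,6S,8S,9S)-2,8-dibromo-9-chloro-1,1,9-trimethyl-5-methylidenespiro[5.5]undecane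
Product: 17 (4R,6S,8S,9S)-4,8-dibromo-9-chloro-5,5,9-trimethyl-1-methylidenespiro[5.5]undecan-2-one, via C2 allylic alcohol epimers 16 (not isolated)
Conditions: SeO2 (0.5 equiv), t-BuOOH, CH2Cl2, 23 °C; then Dess–Martin periodinane, NaHCO3, 23 °C
Reagents that add atoms: selenium dioxide, O=[Se]=O; tert-butyl hydroperoxide, CC(C)(C)OO
Why: Selenium dioxide reacts by an ene reaction and 2,3-sigmatropic shift that returns the double bond to the exocyclic position, and C2 is the only allylic carbon bearing hydrogen (Riley allylic oxidation); since the C2 configuration from this step cannot be predicted with confidence, the alcohol is oxidised in the same flask to the enone (Dess–Martin oxidation).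

Step 13
Reactants: 17 (4R,6S,8S,9S)-4,8-dibromo-9-chloro-5,5,9-trimethyl-1-methylidenespiro[5.5]undecan-2-one
Product: 18 (2R,4R,6S,8S,9S)-4,8-dibromo-9-chloro-5,5,9-trimethyl-1-methylidenespiro[5.5]undecan-2-ol (target)
Conditions: (S)-2-methyl-CBS-oxazaborolidine (0.3 equiv), catecholborane, toluene, −78 °C
Reagents that add atoms: none
Why: The oxazaborolidine binds the ketone with the fully substituted alkenyl carbon C1 as the large group and should deliver hydride to the face that gives the 2R alcohol (Corey–Bakshi–Shibata reduction); this is also the face left open by the axial C11 methylene, so catalyst and substrate control are matched and only 1,2-reduction is expected at −78 °C.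

**Compound list**
1 | 3-methylbut-2-en-1-ol | CC(C)=CCO | starting material
2 | (2R)-2-bromo-3-chloro-3-methylbutan-1-ol | OC[C@@H](Br)C(C)(C)Cl | intermediate
3 | (2R)-2-bromo-3-chloro-3-methylbutyl trifluoromethanesulfonate | FC(F)(F)S(=O)(=O)OC[C@@H](Br)C(C)(C)Cl | intermediate
4 | 5-methylisoxazole | Cc1ccno1 | starting material
5 | (E)-1,3-dichlorobut-2-ene | ClC/C=C(/Cl)C | starting material
6 | sodium enolate of 3-oxobutanenitrile (not isolated) | CC([O-])=CC#N.[Na+] | intermediate
7 | (4E)-2-acetyl-5-chlorohex-4-enenitrile (racemic) | CC(=O)C(C#N)C/C=C(/Cl)C | intermediate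
8 | (6R)-6-bromo-7-chloro-2-[(2E)-3-chlorobut-2-en-1-yl]-7-methyl-3-oxooctanenitrile (both C2 epimers) | N#CC(C/C=C(/Cl)C)C(=O)CC[C@@H](Br)C(C)(C)Cl | intermediate
9 | (1R,3R)-3-bromo-1-[(2E)-3-chlorobut-2-en-1-yl]-2,2-dimethyl-6-oxocyclohexane-1-carbonitrile | N#C[C@]1(C/C=C(/Cl)C)C(=O)CC[C@@H](Br)C1(C)C | intermediate
10 | (1S,3R)-3-bromo-1-[(2E)-3-chlorobut-2-en-1-yl]-6-hydroxy-2,2-dimethylcyclohexane-1-carbaldehyde (both C6 epimers) | O=C[C@]1(C/C=C(/Cl)C)C(O)CC[C@@H](Br)C1(C)C | intermediate
11 | (1R,3R)-3-bromo-1-[(2E)-3-chlorobut-2-en-1-yl]-2,2-dimethyl-6-oxocyclohexane-1-carbaldehyde | O=C[C@]1(C/C=C(/Cl)C)C(=O)CC[C@@H](Br)C1(C)C | intermediate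
12 | (2S,4R)-4-bromo-2-[(2E)-3-chlorobut-2-en-1-yl]-3,3-dimethyl-2-[(E)-2-(trimethylsilyl)ethenyl]cyclohexan-1-one | C[Si](C)(C)/C=C/[C@]1(C/C=C(/Cl)C)C(=O)CC[C@@H](Br)C1(C)C | intermediate
13 | (4R,6S,9S,10S)-4,10-dibromo-9-chloro-5,5,9-trimethylspiro[5.5]undec-7-en-1-one | O=C1CC[C@@H](Br)C(C)(C)[C@]12C=C[C@](C)(Cl)[C@@H](Br)C2 | intermediate
14 | (4R,6R,8S,9S)-4,8-dibromo-9-chloro-5,5,9-trimethylspiro[5.5]undecan-1-one | O=C1CC[C@@H](Br)C(C)(C)[C@]12CC[C@](C)(Cl)[C@@H](Br)C2 | intermediate
15 | (2R,6S,8S,9S)-2,8-dibromo-9-chloro-1,1,9-trimethyl-5-methylidenespiro[5.5]undecane | C=C1CC[C@@H](Br)C(C)(C)[C@]12CC[C@](C)(Cl)[C@@H](Br)C2 | intermediate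
16 | (4R,6S,8S,9S)-4,8-dibromo-9-chloro-5,5,9-trimethyl-1-methylidenespiro[5.5]undecan-2-ol, mixture of C2 epimers (not isolated) | C=C1C(O)C[C@@H](Br)C(C)(C)[C@]12CC[C@](C)(Cl)[C@@H](Br)C2 | intermediate
17 | (4R,6S,8S,9S)-4,8-dibromo-9-chloro-5,5,9-trimethyl-1-methylidenespiro[5.5]undecan-2-one | C=C1C(=O)C[C@@H](Br)C(C)(C)[C@]12CC[C@](C)(Cl)[C@@H](Br)C2 | intermediate
18 | (2R,4R,6S,8S,9S)-4,8-dibromo-9-chloro-5,5,9-trimethyl-1-methylidenespiro[5.5]undecan-2-ol | C=C1[C@H](O)C[C@@H](Br)C(C)(C)[C@]12CC[C@](C)(Cl)[C@@H](Br)C2 | target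

**Step count**
Total: 13 steps. Longest linear sequence: 12 steps (steps 1, 2 and 4 to 13, from 3-methylbut-2-en-1-ol); step 3 is the one-step side branch.

**Steps most likely to fail**

1. Step 9 (Proposed new method). What may go wrong: the bromine electrophile attacks the vinylsilane (ipso-bromodesilylation) instead of the chloroalkene; the bromonium ion is captured by halide instead of carbon; or the secondary cation at C11 rearranges before silicon is lost. Fallback by known chemistry, setting out from 4 and coming back at 14, without a ring-B alkene to reduce: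
   - 5-methylisoxazole 4 would be opened as in step 3 and alkylated with (Z)-1-bromo-2-iodobut-2-ene to give (4Z)-2-acetyl-5-iodohex-4-enenitrile F1.
   - γ-Alkylation of its dianion with 3 as in step 4 would give (6R)-6-bromo-7-chloro-2-[(2Z)-3-iodobut-2-en-1-yl]-7-methyl-3-oxooctanenitrile F2.
   - Solvolytic closure as in step 5 would give (1R,3R)-3-bromo-1-[(2Z)-3-iodobut-2-en-1-yl]-2,2-dimethyl-6-oxocyclohexane-1-carbonitrile F3.
   - i-Bu2AlH reduction and Dess–Martin oxidation as in steps 6 and 7 would give (1S,3R)-3-bromo-6-hydroxy-1-[(2Z)-3-iodobut-2-en-1-yl]-2,2-dimethylcyclohexane-1-carbaldehyde F4 and then (1R,3R)-3-bromo-1-[(2Z)-3-iodobut-2-en-1-yl]-2,2-dimethyl-6-oxocyclohexane-1-carbaldehyde F5.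
   - Wittig methylenation of the aldehyde (Ph3P=CH2, THF, −78 °C) would give (2S,4R)-4-bromo-2-ethenyl-2-[(2Z)-3-iodobut-2-en-1-yl]-3,3-dimethylcyclohexan-1-one F6.
   - Hydroboration of the vinyl group with 9-BBN would give the B-alkyl-9-borabicyclo[3.3.1]nonane F7 (not isolated). Intramolecular B-alkyl Suzuki–Miyaura coupling with the Z-vinyl iodide (Pd(dppf)Cl2, AsPh3, Cs2CO3, DMF/H2O) would close ring B at the same C9–C10 bond as (4R,6R)-4-bromo-5,5,9-trimethylspiro[5.5]undec-8-en-1-one F8.
   - Anti bromochlorination of the C8=C9 alkene with Bu4N+ BrCl2− (CH2Cl2, −78 °C) should give 14, provided Br+ adds anti to the axial C1 and chloride opens at the tertiary carbon; this facial selectivity is the weak point of the fallback.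

2. Step 5. What may go wrong: capture of the bromonium ion at the enol oxygen instead of carbon, slow bond formation at the fully substituted C6, or closure with the nitrile equatorial. Fallback, setting out from 8 and coming back at 9: 8 would be converted with TBSOTf and Et3N (CH2Cl2, −78 °C) into its tert-butyldimethylsilyl enol ether F9. The tertiary chloride would then be ionised with AgOTf and 2,6-di-tert-butyl-4-methylpyridine in CH2Cl2 at −40 °C. The bromonium ion is thus opened by a preformed enol silane in a Mukaiyama-type tertiary alkylation, with no free enol oxygen to compete and in a non-ionising solvent.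

3. Step 10. What may go wrong: slow hydrogen transfer to an alkene flanked by two fully substituted carbons, and loss of the allylic tertiary chloride on long exposure to amine base. Fallback, setting out from 13 and coming back at 14: a ketone-directed homogeneous hydrogenation with [Ir(cod)(PCy3)(py)]PF6 (5 mol %) under H2 (1 atm) in CH2Cl2 at 0 °C replaces diimide transfer. The cationic iridium complex binds the C1 carbonyl and delivers H2 to the nearby C10=C11 bond under neutral conditions.

**Further compounds**
F1 | step 9 | (4Z)-2-acetyl-5-iodohex-4-enenitrile | CC(=O)C(C#N)C/C=C(\I)C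
F2 | step 9 | (6R)-6-bromo-7-chloro-2-[(2Z)-3-iodobut-2-en-1-yl]-7-methyl-3-oxooctanenitrile | N#CC(C/C=C(\I)C)C(=O)CC[C@@H](Br)C(C)(C)Cl
F3 | step 9 | (1R,3R)-3-bromo-1-[(2Z)-3-iodobut-2-en-1-yl]-2,2-dimethyl-6-oxocyclohexane-1-carbonitrile | N#C[C@]1(C/C=C(\I)C)C(=O)CC[C@@H](Br)C1(C)C
F4 | step 9 | (1S,3R)-3-bromo-6-hydroxy-1-[(2Z)-3-iodobut-2-en-1-yl]-2,2-dimethylcyclohexane-1-carbaldehyde (both C6 epimers) | O=C[C@]1(C/C=C(\I)C)C(O)CC[C@@H](Br)C1(C)C
F5 | step 9 | (1R,3R)-3-bromo-1-[(2Z)-3-iodobut-2-en-1-yl]-2,2-dimethyl-6-oxocyclohexane-1-carbaldehyde | O=C[C@]1(C/C=C(\I)C)C(=O)CC[C@@H](Br)C1(C)C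
F6 | step 9 | (2S,4R)-4-bromo-2-ethenyl-2-[(2Z)-3-iodobut-2-en-1-yl]-3,3-dimethylcyclohexan-1-one | C=C[C@]1(C/C=C(\I)C)C(=O)CC[C@@H](Br)C1(C)C
F7 | step 9 | 9-{2-[(1R,3R)-3-bromo-1-[(2Z)-3-iodobut-2-en-1-yl]-2,2-dimethyl-6-oxocyclohexyl]ethyl}-9-borabicyclo[3.3.1]nonane | B1(CC[C@]2(C/C=C(\I)C)C(=O)CC[C@@H](Br)C2(C)C)C2CCCC1CCC2
F8 | step 9 | (4R,6R)-4-bromo-5,5,9-trimethylspiro[5.5]undec-8-en-1-one | O=C1CC[C@@H](Br)C(C)(C)[C@]12CCC(C)=CC2
F9 | step 5 | (6R)-6-bromo-3-[(tert-butyldimethylsilyl)oxy]-7-chloro-2-[(2E)-3-chlorobut-2-en-1-yl]-7-methyloct-2-enenitrile (enol ether geometry not defined) | CC(C)(C)[Si](C)(C)OC(CC[C@@H](Br)C(C)(C)Cl)=C(C#N)C/C=C(/Cl)C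
F0 | step 10 | none | none
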